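Remark on the chemistry: compounds 3, 4, 7 and 9–12 are racemic and are drawn as the enantiomer (or relative configuration) that is carried on after the resolution in steps 8 and 9; the acetal carbon of 17 and 18, the lactol carbon of 19 and the orthoester carbon of 26 and 27 form as epimer mixtures and are drawn without configuration.

## Analysis of the target

Atom labels: ring A is C1 (quaternary, bears C12H2OAc)–C2H2–C3H(OAc)–C4H(OH)–C5Me2–C6 (quaternary). The cage is C6, C7H2, the cyclopropane C8H–C9H–C10(CH3) and C11H(OAc), joined by C6–C7, C7–C8, C9–C1, C10–C11 and C11–C6.

The cage of 28 is a tricyclo[2.2.1.0^2,6]heptane (nortricyclene): apex C6 carries the three one-carbon bridges C7, C1 and C11, and each bridge ends on one cyclopropane carbon. Ring A is fused across C1–C6, so C5, C6 and C1 are three contiguous fully substituted carbons. Of the eight stereocentres, C6, C8, C9 and C10 are locked to one another by the cage. What must be chosen is the sense of C1 (C2 towards the C11 bridge, C12 towards the C7 bridge), C11 (acetoxy towards C7, away from ring A), the cis C3/C4 oxygens (both on the ring A face that carries C12; C3–O axial and acetylated, C4–O equatorial and free), and the absolute configuration. The C11 acetate is cyclopropylcarbinylic and ionizes easily, the C3 acetate and C4 hydroxyl can exchange the acyl group, and diketone precursors of the cage are non-enolizable 1,3-diketones open to retro-Claisen or retro-aldol cleavage. The hard parts are the crowded C5–C6–C1 array, placing C2 and C12 correctly on a quaternary C1 of a rigid cage, and telling four oxygens apart. The strategy rests on one feature: C2 lies on the C11 side of C1, within bonding reach (in a model) of a group hung on a C11 oxygen that points to C1, so a two-carbon unit C2–C3 tethered to that oxygen can reach C1 only from the correct face.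

## Retrosynthetic reasoning

**28 back to 25 (via 27 and 26).** The last operation only distinguishes oxygens. The C3 and C4 oxygens are tied into cyclic orthoacetate 26, the C12 hydroxyl is acetylated (27), and the orthoester is opened. The forward step must release the ester on the axial C3 oxygen and leave C4–OH free; this is the normal course of orthoester opening, and the neopentyl position of C4 supports it.

**25 back to 24.** The C3–O and C4–O bonds are cut together to the ring A alkene. Both oxygens sit on the face that carries C12, so the axial C12 hydroxymethyl of 24, 1,3 to C3, can steer a syn-dihydroxylation. The other face is covered by C11 and the hydrogen it turns under the ring.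

**24 back to 23.** C12–O is traced to C12–B. Boron serves as a masked hydroxyl that stays inert while C11 is inverted, and it is the activating group of the radical acceptor in the key step.

**23 back to 21 (via 22).** The acetate of 23 points to C7, whereas the anchoring oxygen points to C1, so the C11–O bond is cut and re-formed. Sulfonate 22 ionizes to the cyclopropane-stabilized C11 cation, and acetate should enter from the C7 flank because the C1 flank is occupied by C2, ring A and the leaving group. Oxidation followed by hydride reduction would not invert: hydride would also come from the C7 flank and return 21.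

**21 back to 20.** Ring A is opened at C3=C4. Ring-closing metathesis fits because the allyl group on C1 and the vinyl group on C5 are held side by side across C1–C6, and the alkene it leaves is the site of the diol.

**20 back to 19 and 18.** The terminal allyl carbon is removed (methylenation of the open form of lactol 19), and 19 comes from mixed acetal 18 by hydrolysis. C3 was therefore an acetal carbon bound to the C11 oxygen.

**18 back to 17 (key disconnection).** C1–C2 is cut homolytically. This removes the quaternary stereocentre C1 and leaves bromoacetal 17, in which C2 hangs on the C11 oxygen and C1 is part of an exocyclic alkenylboronate. Forward, the C2 radical must add to C1 (6-exo) and not to C12; the tether fixes the face.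

**17 back to 15 and 16.** The acetal C–O bond and the C–Br bond are cut: 17 is the bromoacetalization product of alcohol 15 and 16. The C11–O bond is untouched, so 15 must already have the anchor configuration. Both acetal epimers are usable.

**15 back to 14, then 12 and 13.** The cage is made racemic, so 15 is traced through diastereomeric ester 14 (from racemate 12 and 13). The resolution sits at the last hydroxyl-bearing intermediate before the bromoacetal.

**12 back to 10 (via 11) and 9.** The hydroxyl of 12 points to C1, and hydride addition to ketone 9 should not deliver that. The flank of trigonal C1 is the open side of the C11 carbonyl, while the C7 methylene turns a hydrogen into the other trajectory, so reduction should give 10 with the hydroxyl towards C7. Alcohol 12 is therefore derived from 10 by inversion through sulfonate 11: the same C11 cation, here taking up the oxygen nucleophile from the open C1 flank.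

**9 back to 7 and 8.** C1=C12 is cut; 9 is the boron-Wittig product of dione 7 and 8. C1 is the less shielded ketone (its cyclopropane neighbour C9 carries hydrogen; C10 next to C11 carries methyl). Olefinating before reducing also removes the β-ketol relationship that would let a C11 alkoxide fragment the cage.

**7 back to 5 and 6.** Three cage bonds are cut at once: C6–C7, C8–C9 and C8–C10. The two carbons of 6 become C7 and C8. The forward cascade must alkylate hindered C6 and then close two rings; either sense of the second addition gives the same cage.

**5 back to 4, 3, then 1 and 2.** Enedione 5 is the oxidation product of hydroxy enone 4, which is the Piancatelli isomer of furyl carbinol 3. Carbinol 3 is cut at C5–C6 into 1 and 2, so the C5–C6 bond with its gem-dimethyl and vinyl groups is made in the first step rather than by a late alkylation next to a quaternary centre.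

## Alternatives that were turned down

**Alternative 1:** The cut is C5–C6. The forward key step is a thermal Claisen rearrangement in which an O–C3 bond breaks while C5–C6 forms, contracting an oxygen heterocycle to the ring A cyclohexene and giving spiro ketone A1.
- For it: the step is concerted, it makes the most hindered bond of the molecule with transfer of chirality from C3, and the ring A alkene arrives where the diol is needed. An enantioselective entry without resolution is conceivable, and on that point it is stronger than the chosen route.
- Against it: A1 contains only ring A and a cyclopentanone. The cage must still be built by bonding C9 (the sulfonylmethyl arm on C1) to both C8 and C10, which needs enone formation, conjugate addition and a 1,3-elimination after the key step. The rearrangement must also join a fully substituted enol ether carbon to a dimethyl-substituted alkene terminus, and C1 has to be set independently beforehand.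
- Comparison: the chosen route makes C5–C6 trivially in step 1, obtains the whole cage in one operation, and uses the cage itself to set C1.

**Alternative 2:** The cuts are C1–C6 and C9–C10. The forward key step is an intramolecular Diels–Alder reaction between a diene unit C6=C7–C8=C10 (C11 as ketal carbon between its ends) and a tethered dienophile unit C1=C9, giving norbornene A2.
- For it: one thermal step forms ring A and a bicycle and sets C1, C6 and C10. The C3/C4 oxygens can come from the chiral pool as an acetonide, so neither resolution nor late dihydroxylation is needed; here it is stronger than the chosen route.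
- Against it: the cycloaddition must bond a fully substituted diene terminus (next to quaternary C5) to a fully substituted dienophile carbon, creating three contiguous quaternary carbons in one transition state. The diene type dimerizes readily. A2 still lacks the C8–C9 cyclopropane bond, which would have to be closed from the nitro-bearing C9 onto C7=C8 within the equilibrating norbornenyl/nortricyclyl manifold, and the C11 configuration remains unsolved.
- Comparison: the chosen route closes the cyclopropane in the cage-forming step and attacks C1 with a small primary radical from a short tether.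

**Alternative 3:** The cuts are C1–C6 and, temporarily, C9–C11. The forward key step is an intramolecular enone–alkene photocycloaddition giving cyclobutane A3, followed later by a 1,2-shift of C9 from C11 to C10.
- For it: photocycloadditions join crowded quaternary carbons under mild conditions, and the tether controls the C1/C6 relationship as reliably as the tether of the chosen route does. The diol can again come from the chiral pool.
- Against it: straight versus crossed regiochemistry at a tetrasubstituted enone carbon is uncertain. After A3 the route needs methyl addition at C10, a pinacol-type shift with correct bond alignment, and then a cyclopropane closure onto an unactivated C8. Stereocentres at C9 and C11 are made only to be destroyed, and the sequence is the longest of all.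
- Comparison: the chosen route needs no skeletal rearrangement and has the cyclopropane from the start.

Key step: step 11

## Steps

Step 1
Reactants: 1 3-methylfuran-2-carbaldehyde; 2 prenyl bromide (1-bromo-3-methylbut-2-ene)
Product: 3 (±)-2,2-dimethyl-1-(3-methylfuran-2-yl)but-3-en-1-ol
Conditions: Zn, sat. aq. NH4Cl/THF, 0 → 25 °C
Reagents that add atoms: none
Why: Barbier allylation; the prenylzinc species reacts through its γ-carbon (SE2′), so the aldehyde carbon (C6) is bonded to the dimethyl-substituted carbon (C5) and the vinyl group is in place.

Step 2
Reactants: 3 (±)-2,2-dimethyl-1-(3-methylfuran-2-yl)but-3-en-1-ol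
Product: 4 (±)-trans-4-hydroxy-2-methyl-5-(2-methylbut-3-en-2-yl)cyclopent-2-en-1-one
Conditions: ZnCl2, dioxane/H2O, 80 °C
Reagents that add atoms: water, O
Why: Piancatelli rearrangement: ionization of the furyl carbinol, water addition at the free furan α-position, ring opening and conrotatory 4π closure. The trans relationship is the usual outcome but both stereocentres are erased in steps 3 and 4.

Step 3
Reactants: 4 (±)-trans-4-hydroxy-2-methyl-5-(2-methylbut-3-en-2-yl)cyclopent-2-en-1-one
Product: 5 4-methyl-2-(2-methylbut-3-en-2-yl)cyclopent-4-ene-1,3-dione
Conditions: CrO3, aq. H2SO4, acetone, 0 °C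
Reagents that add atoms: none
Why: Jones oxidation of the allylic secondary alcohol, the standard way from Piancatelli hydroxy enones to 2-substituted cyclopent-4-ene-1,3-diones; the isolated vinyl group should survive at 0 °C.

Step 4
Reactants: 5 4-methyl-2-(2-methylbut-3-en-2-yl)cyclopent-4-ene-1,3-dione; 6 vinyltriphenylphosphonium bromide
Product: 7 (±)-cage dione, 2-methyl-4-(2-methylbut-3-en-2-yl)tricyclo[2.2.1.0^2,6]heptane-3,5-dione (ketones at C1 and C11, methyl on C10, side chain on C6)
Conditions: NaH, THF, 0 °C; then 6, DMF, 25 → 60 °C
Reagents that add atoms: none
Why: Michael–Michael–ring closure (bicycloannulation of a cyclic enone α′-anion with a vinylphosphonium salt): the C6 anion adds to 6 (C6–C7), the ylide carbon C8 adds across the ring to the enedione, and the resulting ketone enolate expels Ph3P from C8 to close the cyclopropane. Either alkene carbon may be attacked first with the same result, the cage fixes C6, C8, C9 and C10 relative to one another, and a non-nucleophilic base avoids retro-Claisen cleavage of the product.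

Step 5
Reactants: 7 (±)-cage dione; 8 bis[(pinacolato)boryl]methane
Product: 9 (±)-C11 ketone with exocyclic (E)-alkenylboronate C1=C12H–B(pin), boron trans to C6
Conditions: 8, lithium 2,2,6,6-tetramethylpiperidide (LiTMP), THF, 0 °C; then 7, −78 → 0 °C
Reagents that add atoms: none
Why: Boron-Wittig olefination; the lithiated diborylmethane should add to the less shielded C1 carbonyl (neighbour C9–H, against C10–CH3 beside C11) and the adduct collapses by syn B–O elimination with boron away from the bulkier C6. Immediate capture of the alkoxide by boron should suppress retro-aldol opening.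

Step 6
Reactants: 9 (±)-C11 ketone with C1 alkenylboronate
Product: 10 (±)-C11 alcohol with the hydroxyl pointing to C7
Conditions: NaBH4, MeOH, 0 °C
Reagents that add atoms: none
Why: Hydride reduction of a strained, non-enolizable ketone; as with 7-norbornenone-type ketones the reagent should approach over the trigonal bridge (C1), because the C7 methylene turns a hydrogen into the other trajectory, so the hydroxyl ends on the C7 side. The alkenylboronate is inert to NaBH4.

Step 7
Reactants: 10 (±)-C11 alcohol with the hydroxyl pointing to C7
Product: 12 (±)-C11 epimer of 10 with the hydroxyl pointing to C1 (anchor alcohol), via methanesulfonate 11 (not isolated)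
Conditions: Ms2O, Et3N, CH2Cl2, −20 °C; then acetone/H2O, NaHCO3, 25 °C
Reagents that add atoms: water, O
Why: Solvolysis of a cyclopropylcarbinyl (3-nortricyclyl) sulfonate; the C11 cation is stabilized by the C10 cyclopropane, and water should enter from the open flank of trigonal C1, opposite the departing sulfonate, which inverts C11. Ms2O avoids chloride capture.

Step 8
Reactants: 12 (±)-anchor alcohol; 13 (1S)-(−)-camphanic chloride
Product: 14 (1S)-camphanic ester of the anchor alcohol, the diastereomer with the cage configuration of 28
Conditions: 13, Et3N, DMAP, CH2Cl2, 25 °C; separation of the two diastereomeric esters by chromatography or crystallization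
Reagents that add atoms: none
Why: Classical resolution through diastereomeric esters; the acyl chloride has no α-hydrogen and cannot racemize, and the camphanoyl group serves as internal reference for assigning the absolute configuration of 14 crystallographically.

Step 9
Reactants: 14 (1S)-camphanic ester of the anchor alcohol
Product: 15 anchor alcohol as single enantiomer (C11 hydroxyl pointing to C1, exocyclic C1 alkenylboronate)
Conditions: K2CO3, MeOH, 40 °C
Reagents that add atoms: none
Why: Transesterification at the acyl carbon; the C11–O bond is not broken, so the configuration is kept, and the pinacol alkenylboronate tolerates carbonate in methanol.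

Step 10
Reactants: 15 anchor alcohol; 16 ethyl vinyl ether
Product: 17 2-bromo-1-ethoxyethyl acetal of 15 at the C11 oxygen (both acetal epimers), with the C1 alkenylboronate
Conditions: 16, NBS, CH2Cl2, −40 → 0 °C
Reagents that add atoms: N-bromosuccinimide, O=C1CCC(=O)N1Br
Why: Bromoacetalization (preparation of a Ueno–Stork precursor): the bromonium ion of the enol ether is opened by the C11 hydroxyl, leaving the C11–O bond intact. The electron-rich enol ether should react with NBS far faster than the alkenylboronate or the hindered vinyl group.

Step 11
Reactants: 17 bromoacetal with C1 alkenylboronate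
Product: 18 cage-fused 2-ethoxytetrahydropyran (O on C11, C2 on C1) with quaternary C1 and C12H2–B(pin)
Conditions: Bu3SnH (slow addition), AIBN (cat.), benzene, 80 °C, high dilution
Reagents that add atoms: none
Why: Ueno–Stork haloacetal radical cyclization onto an alkenylboronate: Bu3Sn• abstracts bromine and leaves a primary radical at C2, tied through the acetal carbon (future C3) to the C11 oxygen. That oxygen points to C1, so the radical adds to C1 in a 6-exo-trig closure through a six-membered array (C11, O, acetal C, C2, C1, C6) of which three atoms are locked in the cage; this forms C1–C2 and closes the temporary tetrahydropyran. The adduct radical at C12 is α to boron, stabilized by the vacant boron orbital, and is quenched by Bu3SnH to the CH2B(pin) group. C1 is the one new stereocentre and the tether controls it: an oxygen on the C11 bridge can deliver C2 only to the C11 face of the exocyclic alkene, which places C12 on the C7 side as in 28. The selectivity needed is exo attack at C1 over 7-endo attack at C12 and over reduction of the open radical. It is secured by the boron substituent (it makes the exo adduct the stabilized radical and its pinacol ester shields C12), by the rigid cage holding radical and acceptor together, and by slow stannane addition keeping the hydride concentration low. Both acetal epimers cyclize and the alkene geometry is lost at C12, so neither matters. The closest known chemistry is the bromoacetal cyclization and radical addition to alkenylboronic esters.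

Step 12
Reactants: 18 cage-fused 2-ethoxytetrahydropyran
Product: 19 corresponding lactol (2-hydroxytetrahydropyran, in equilibrium with the C11-hydroxy aldehyde)
Conditions: AcOH/H2O/THF (3:1:1), 45 °C
Reagents that add atoms: water, O
Why: Hydrolysis of the mixed acetal; both acetal epimers converge, and the alkyl pinacol boronate and the C11–O bond should be stable to dilute acetic acid.

Step 13
Reactants: 19 lactol
Product: 20 C1-allyl compound with C12H2–B(pin), the 2-methylbut-3-en-2-yl group on C6 and the free C11 hydroxyl pointing to C1
Conditions: Ph3PCH3Br, KN(SiMe3)2, THF, 0 → 40 °C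
Reagents that add atoms: methyltriphenylphosphonium bromide, C[P+](c1ccccc1)(c1ccccc1)c1ccccc1.[Br-]
Why: Wittig methylenation of the open hydroxy aldehyde form of the lactol; it turns C2–C3 into the allyl group and releases the C11 hydroxyl without touching its configuration.

Step 14
Reactants: 20 C1-allyl compound
Product: 21 ring A cyclohexene (C3=C4) with C12H2–B(pin) and the C11 hydroxyl pointing to C1
Conditions: second-generation Grubbs catalyst RuCl2(=CHPh)(PCy3)(H2IMes) (5 mol%), CH2Cl2, 40 °C
Reagents that add atoms: none
Why: Ring-closing metathesis; the allyl group on C1 and the vinyl group on C5 are held gauche across C1–C6, so closure to the six-membered ring is favoured and is driven by loss of ethylene. Free hydroxyl and alkylboronate are tolerated.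

Step 15
Reactants: 21 ring A cyclohexene with the C11 hydroxyl pointing to C1
Product: 23 ring A cyclohexene with C11 acetate (acetoxy pointing to C7) and C12H2–B(pin), via methanesulfonate 22 (not isolated)
Conditions: Ms2O, Et3N, CH2Cl2, −20 °C; then KOAc, AcOH, 40 °C
Reagents that add atoms: acetic acid, CC(=O)O
Why: Acetolysis of the nortricyclyl sulfonate through the cyclopropane-stabilized C11 cation; the C1 flank is now blocked by C2, ring A and the leaving group, so acetate should enter from the C7 flank. This inverts C11 to the configuration of 28.

Step 16
Reactants: 23 C11 acetate with C12H2–B(pin)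
Product: 24 C12 primary alcohol with C11 acetate and ring A alkene
Conditions: NaBO3·4H2O, THF/H2O, 25 °C
Reagents that add atoms: sodium perborate, [Na+].[O-]B1OO1
Why: Oxidation of the alkylboronate by 1,2-migration from boron to oxygen; mild perborate should leave the hindered C11 acetate intact.

Step 17
Reactants: 24 C12 primary alcohol with ring A alkene
Product: 25 triol (C12–OH, cis C3–OH and C4–OH on the face of C12) with C11 acetate
Conditions: OsO4 (1.05 equiv), TMEDA, CH2Cl2, −78 °C; then aq. Na2SO3, THF, 40 °C
Reagents that add atoms: osmium tetroxide, O=[Os](=O)(=O)=O
Why: Hydrogen-bond-directed syn-dihydroxylation (OsO4·TMEDA); the axial C12 hydroxymethyl lies 1,3 to C3 on the face to be oxidized and should deliver the reagent there, while the opposite face is covered by C11 and its inward hydrogen. This sets C3 and C4.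

Step 18
Reactants: 25 triol
Product: 28 target triacetate CNP0197219.1, via cyclic orthoacetate 26 (not isolated), via orthoacetate C12 acetate 27 (not isolated)
Conditions: MeC(OMe)3, CSA (cat.), CH2Cl2, 25 °C; then Ac2O, pyridine, DMAP (cat.), 0 → 25 °C; then 80% aq. AcOH, 25 °C
Reagents that add atoms: trimethyl orthoacetate, CC(OC)(OC)OC; acetic anhydride, CC(=O)OC(C)=O; water, O
Why: Orthoester-mediated regioselective monoacylation of a cis-diol: the cyclic orthoacetate ties up the C3 and C4 oxygens, so only C12–OH is acetylated. Acidic opening through the dioxolan-2-ylium ion should release the ester on the axial C3 oxygen and the free hydroxyl on the equatorial, neopentyl C4.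

## Compound list

1 | 3-methylfuran-2-carbaldehyde | Cc1ccoc1C=O | starting material
2 | prenyl bromide (1-bromo-3-methylbut-2-ene) | CC(C)=CCBr | starting material
3 | (±)-2,2-dimethyl-1-(3-methylfuran-2-yl)but-3-en-1-ol | C=CC(C)(C)C(O)c1occc1C | intermediate
4 | (±)-trans-4-hydroxy-2-methyl-5-(2-methylbut-3-en-2-yl)cyclopent-2-en-1-one | C=CC(C)(C)[C@@H]1[C@@H](O)C=C(C)C1=O | intermediate
5 | 4-methyl-2-(2-methylbut-3-en-2-yl)cyclopent-4-ene-1,3-dione | C=CC(C)(C)C1C(=O)C=C(C)C1=O | intermediate
6 | vinyltriphenylphosphonium bromide | [Br-].C=C[P+](c1ccccc1)(c1ccccc1)c1ccccc1 | starting material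
7 | (±)-cage dione, 2-methyl-4-(2-methylbut-3-en-2-yl)tricyclo[2.2.1.0^2,6]heptane-3,5-dione (C1 and C11 ketones) | C=CC(C)(C)[C@@]12C[C@@H]3[C@H](C2=O)[C@]3(C)C1=O | intermediate
8 | bis[(pinacolato)boryl]methane | CC1(C)OB(CB2OC(C)(C)C(C)(C)O2)OC1(C)C | starting material
9 | (±)-C11 ketone with exocyclic (E)-C1=C12H–B(pin) | C=CC(C)(C)[C@@]12C[C@@H]3[C@H](/C2=C\B4OC(C)(C)C(C)(C)O4)[C@]3(C)C1=O | intermediate
10 | (±)-C11 alcohol, hydroxyl pointing to C7, C1 alkenylboronate | C=CC(C)(C)[C@@]12C[C@@H]3[C@H](/C2=C\B4OC(C)(C)C(C)(C)O4)[C@]3(C)[C@H]1O | intermediate
11 | (±)-methanesulfonate of 10 | C=CC(C)(C)[C@@]12C[C@@H]3[C@H](/C2=C\B4OC(C)(C)C(C)(C)O4)[C@]3(C)[C@H]1OS(C)(=O)=O | intermediate (not isolated)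
12 | (±)-anchor alcohol, C11 hydroxyl pointing to C1, C1 alkenylboronate | C=CC(C)(C)[C@@]12C[C@@H]3[C@H](/C2=C\B4OC(C)(C)C(C)(C)O4)[C@]3(C)[C@@H]1O | intermediate
13 | (1S)-(−)-camphanic chloride | O=C(Cl)[C@@]12CC[C@@](C)(C(=O)O1)C2(C)C | starting material
14 | (1S)-camphanic ester of the anchor alcohol, diastereomer with the cage configuration of 28 | C=CC(C)(C)[C@@]12C[C@@H]3[C@H](/C2=C\B4OC(C)(C)C(C)(C)O4)[C@]3(C)[C@@H]1OC(=O)[C@@]56CC[C@@](C)(C(=O)O5)C6(C)C | intermediate
15 | anchor alcohol, single enantiomer | C=CC(C)(C)[C@@]12C[C@@H]3[C@H](/C2=C\B4OC(C)(C)C(C)(C)O4)[C@]3(C)[C@@H]1O | intermediate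
16 | ethyl vinyl ether | C=COCC | starting material
17 | bromoacetal of 15 (2-bromo-1-ethoxyethyl ether at the C11 oxygen, both acetal epimers) | C=CC(C)(C)[C@@]12C[C@@H]3[C@H](/C2=C\B4OC(C)(C)C(C)(C)O4)[C@]3(C)[C@@H]1OC(OCC)CBr | intermediate
18 | cage-fused 2-ethoxytetrahydropyran with quaternary C1 and C12H2–B(pin) | CC1(C)OB(C[C@]23CC(OCC)O[C@@H]4[C@@]2(C(C)(C)C=C)C[C@@H]5[C@H]3[C@]45C)OC1(C)C | intermediate
19 | corresponding lactol | CC1(C)OB(C[C@]23CC(O)O[C@@H]4[C@@]2(C(C)(C)C=C)C[C@@H]5[C@H]3[C@]45C)OC1(C)C | intermediate
20 | C1-allyl, C1-CH2B(pin) cage alcohol (C11 hydroxyl pointing to C1, vinyl on C5) | C=CC(C)(C)[C@@]12C[C@@H]3[C@H]([C@]2(CC=C)CB4OC(C)(C)C(C)(C)O4)[C@]3(C)[C@@H]1O | intermediate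
21 | ring A cyclohexene with C12H2–B(pin), C11 hydroxyl pointing to C1 | CC1(C)OB(C[C@]23CC=CC(C)(C)[C@]24C[C@@H]5[C@H]3[C@]5(C)[C@@H]4O)OC1(C)C | intermediate
22 | methanesulfonate of 21 | CC1(C)OB(C[C@]23CC=CC(C)(C)[C@]24C[C@@H]5[C@H]3[C@]5(C)[C@@H]4OS(C)(=O)=O)OC1(C)C | intermediate (not isolated)
23 | ring A cyclohexene with C11 acetate (acetoxy pointing to C7) and C12H2–B(pin) | CC1(C)OB(C[C@]23CC=CC(C)(C)[C@]24C[C@@H]5[C@H]3[C@]5(C)[C@H]4OC(C)=O)OC1(C)C | intermediate
24 | C12 alcohol with C11 acetate and ring A alkene | OC[C@]12CC=CC(C)(C)[C@]13C[C@@H]4[C@H]2[C@]4(C)[C@H]3OC(C)=O | intermediate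
25 | triol (C12–OH, cis C3–OH/C4–OH) with C11 acetate | OC[C@]12C[C@H](O)[C@H](O)C(C)(C)[C@]13C[C@@H]4[C@H]2[C@]4(C)[C@H]3OC(C)=O | intermediate
26 | cyclic C3,C4 orthoacetate (1-methoxyethylidene) of 25 | OC[C@]12C[C@@H]5OC(C)(OC)O[C@@H]5C(C)(C)[C@]13C[C@@H]4[C@H]2[C@]4(C)[C@H]3OC(C)=O | intermediate (not isolated)
27 | C12 acetate of 26 | CC(=O)OC[C@]12C[C@@H]5OC(C)(OC)O[C@@H]5C(C)(C)[C@]13C[C@@H]4[C@H]2[C@]4(C)[C@H]3OC(C)=O | intermediate (not isolated)
28 | CNP0197219.1 | CC(=O)OC[C@]12C[C@H](OC(C)=O)[C@H](O)C(C)(C)[C@]13C[C@@H]1[C@H]2[C@]1(C)[C@H]3OC(C)=O | target

## Step count and least certain steps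

Total step count: 18. Longest linear sequence: 18 steps (from 1; the route is linear).

**Step 11 (key step).** The most likely failure is closure in the 7-endo mode at C12 or hydrogen transfer to the open C2 radical before cyclization. Exo attack has to create a quaternary centre beside quaternary C6, and a model shows the short tether forcing an attack angle on C1 well below the preferred value.
Fallback (polar, untethered, substrate-controlled), from 15 back to the route at 24:
- 15 is oxidized at C11 (Dess–Martin periodinane, CH2Cl2) to the single-enantiomer keto alkenylboronate F1.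
- NaBO3·4H2O converts the alkenylboronate into the C1-formyl ketone F2.
- KN(SiMe3)2 and allyl bromide (THF, −78 °C) alkylate the exocyclic aldehyde enolate to the C1-allyl keto aldehyde F3. The electrophile should enter from the flank of the trigonal C11 carbonyl, the same open side used by hydride in step 6 seen from the other bridge, which again puts C2 on the C11 side and C12 on the C7 side.
- Ring-closing metathesis with the ruthenium catalyst of step 14 gives the ring A keto aldehyde F4.
- Equilibrating Meerwein–Ponndorf–Verley reduction (Al(OiPr)3, iPrOH, toluene, 90 °C) should give the C11,C12-diol F5 with the C11 hydroxyl on the thermodynamically preferred C7 side.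
- Ac2O/pyridine/DMAP gives the diacetate F6, and K2CO3/MeOH at 0 °C removes the primary acetate to return to 24.

**Step 4.** Either the first conjugate addition fails at the hindered C6 (attack through oxygen, or none), or the cascade stalls before a ketone enolate expels Ph3P in the three-membered ring closure. Adventitious nucleophiles could also cleave the strained 1,3-diketone.
Fallback (staged annulation with a nitronate donor and nitrite as leaving group), from 5 to 7: 5 is added under mild amine catalysis (Et3N, MeCN) to nitroethylene, released in situ from 2-nitroethyl benzoate, to give the isolable nitroethyl dione F7. K2CO3 in DMSO at 60 °C then forms the nitronate, which adds to the enedione, and the enolate displaces nitrite to close the cyclopropane, giving 7.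

**Step 5.** Addition at the wrong carbonyl (C11) or retro-aldol fragmentation of the β-keto alkoxide adduct are the risks, because both ketones are neopentyl-like and the dione is strained.
Fallback (halo-olefination, then borylation), from 7 to 9: Wittig bromomethylenation ((bromomethyl)triphenylphosphonium bromide, NaN(SiMe3)2, THF, −78 °C) gives the C1 bromomethylene ketone F8. Miyaura borylation (B2pin2, PdCl2(dppf), KOAc, dioxane, 80 °C) converts it into 9.

**Step 7.** Skeletal leakage of the C11 cation into the norbornenyl (homoallyl) manifold, or poor facial selectivity of water capture, would erode the anchor alcohol. The C10 methyl group favours the ring-opened alkene, and the two flanks differ only by one hydrogen.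
Fallback (set C11 by hydride with the C1 flank blocked, then olefinate), from 7 to 12:
- Selective ketalization of the less hindered C1 carbonyl (1,2-bis(trimethylsilyloxy)ethane, TMSOTf cat., CH2Cl2, −40 °C) gives the C1 dioxolane ketone F9.
- NaBH4 now meets a tetrahedral, oxygen-bearing C1 and should add from the C7 flank to give the ketal alcohol F10 with the hydroxyl towards C1.
- PPTS in aqueous acetone frees the hydroxy ketone F11, and TMSCl/imidazole gives its silyl ether F12, which prevents retro-aldol cleavage under base.
- Boron-Wittig olefination as in step 5 gives the silyl ether F13, and K2CO3/MeOH removes the silyl group to reach 12.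

**Step 15.** The same cation could rearrange to norbornenyl acetates, or the ring A alkene could take part, instead of clean capture at C11 from the C7 flank.
Fallback (thermodynamic control through the ketone), from 21 to 23: Dess–Martin oxidation gives the C11 ketone F14. Equilibrating Meerwein–Ponndorf–Verley reduction (Al(OiPr)3, iPrOH with a trace of acetone, toluene, 100 °C) should give the C11 epimer F15 with the hydroxyl towards C7, because the other position is compressed against C2. Ac2O/DMAP then gives 23.

## Further compounds

F1 | step 11 | single-enantiomer C11 ketone with exocyclic (E)-C1=C12H–B(pin) | C=CC(C)(C)[C@@]12C[C@@H]3[C@H](/C2=C\B4OC(C)(C)C(C)(C)O4)[C@]3(C)C1=O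
F2 | step 11 | C1-formyl C11 ketone (C1–H, either C1 epimer) | C=CC(C)(C)[C@@]12C[C@@H]3[C@H](C2C=O)[C@]3(C)C1=O
F3 | step 11 | C1-allyl C1-formyl C11 ketone (allyl on the C11 side) | C=CC(C)(C)[C@@]12C[C@@H]3[C@H]([C@]2(CC=C)C=O)[C@]3(C)C1=O
F4 | step 11 | ring A cyclohexene with C12 aldehyde and C11 ketone | O=C[C@]12CC=CC(C)(C)[C@]13C[C@@H]4[C@H]2[C@]4(C)C3=O
F5 | step 11 | ring A cyclohexene C11,C12-diol (C11 hydroxyl pointing to C7) | OC[C@]12CC=CC(C)(C)[C@]13C[C@@H]4[C@H]2[C@]4(C)[C@H]3O
F6 | step 11 | ring A cyclohexene C11,C12-diacetate | CC(=O)OC[C@]12CC=CC(C)(C)[C@]13C[C@@H]4[C@H]2[C@]4(C)[C@H]3OC(C)=O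
F7 | step 4 | (±)-4-methyl-2-(2-methylbut-3-en-2-yl)-2-(2-nitroethyl)cyclopent-4-ene-1,3-dione (enantiomer leading to 7 as drawn) | C=CC(C)(C)[C@]1(CC[N+](=O)[O-])C(=O)C=C(C)C1=O
F8 | step 5 | (±)-C11 ketone with exocyclic C1 bromomethylene (major alkene isomer drawn) | C=CC(C)(C)[C@@]12C[C@@H]3[C@H](/C2=C\Br)[C@]3(C)C1=O
F9 | step 7 | (±)-C1 ethylene ketal of 7 | C=CC(C)(C)[C@@]12C[C@@H]3[C@H](C24OCCO4)[C@]3(C)C1=O
F10 | step 7 | (±)-C1 ethylene ketal C11 alcohol (hydroxyl pointing to C1) | C=CC(C)(C)[C@@]12C[C@@H]3[C@H](C24OCCO4)[C@]3(C)[C@@H]1O
F11 | step 7 | (±)-C11-hydroxy C1 ketone (hydroxyl pointing to C1) | C=CC(C)(C)[C@@]12C[C@@H]3[C@H](C2=O)[C@]3(C)[C@@H]1O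
F12 | step 7 | (±)-trimethylsilyl ether of F11 | C=CC(C)(C)[C@@]12C[C@@H]3[C@H](C2=O)[C@]3(C)[C@@H]1O[Si](C)(C)C
F13 | step 7 | (±)-trimethylsilyl ether of 12 | C=CC(C)(C)[C@@]12C[C@@H]3[C@H](/C2=C\B4OC(C)(C)C(C)(C)O4)[C@]3(C)[C@@H]1O[Si](C)(C)C
F14 | step 15 | ring A cyclohexene C11 ketone with C12H2–B(pin) | CC1(C)OB(C[C@]23CC=CC(C)(C)[C@]24C[C@@H]5[C@H]3[C@]5(C)C4=O)OC1(C)C
F15 | step 15 | C11 epimer of 21 (hydroxyl pointing to C7) | CC1(C)OB(C[C@]23CC=CC(C)(C)[C@]24C[C@@H]5[C@H]3[C@]5(C)[C@H]4O)OC1(C)C
A1 | alternative 1 | spiro[4.5]decenone from the Claisen ring contraction (benzyloxymethyl and phenylsulfonylmethyl on C1, ring A alkene, methylcyclopentanone) | c1ccccc1COC[C@]1(CS(=O)(=O)c2ccccc2)CC=CC(C)(C)[C@]13CC[C@H](C)C3=O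
A2 | alternative 2 | ring A-fused 7,7-dimethoxynorbornene with C1 methyl ester, C9 nitro group and C3/C4 acetonide | COC(=O)[C@]12C[C@@H]3OC(C)(C)O[C@@H]3C(C)(C)[C@]14C=C[C@@](C)(C4(OC)OC)[C@@H]2[N+](=O)[O-]
A3 | alternative 3 | tricyclic cyclobutane photoadduct with C10 ketone, silyloxy groups on C9 and C11 and C3/C4 acetonide | c1ccccc1COC[C@]12C[C@@H]3OC(C)(C)O[C@@H]3C(C)(C)[C@]14CCC(=O)[C@]4(O[Si](C)(C)C(C)(C)C)[C@@H]2O[Si](C)(C)C(C)(C)C
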